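All runs come from a simulation with made-up constants; noise was put on by code.

A closed, stirred flask of constant volume holds substrate and free enzyme at a set temperature, and target forms in it.

common to all: substrate 0.050 M

|  | free enzyme | temperature | remark | time |
|---|---|---|---|---|
| oak | 2.5 µM | −10 °C | run made earlier |  |
| north-west | 5.0 µM | −10 °C |  | 40 min |
| south | 5.0 µM | 40 °C |  | 40 min |
| east | 5.0 µM | −35 °C |  | 40 min |
| north-east | 5.0 µM | 15 °C |  | 40 min |

- oak (time / min: target / %, substrate / %): 2.00: 7, 90; 4.00: 14, 86; 6.00: 20, 80; 8.00: 27, 79

(standard deviation of a reading: 2 percentage points)

- the earlier runs do not show what temperature does; that part of a forecast is a guess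
- no earlier run changes the charge of free enzyme; that part of a forecast is a guess

- the flask with the highest amount of target, in percent of the substrate charged ("all alike" if they lie within 1.5 percentage points) (north-west / south / east / north-east / all alike)
- final target, as a percentage of the substrate charged, in north-west
- final target, as a percentage of the substrate charged, in south
- final target, as a percentage of the substrate charged, in east
- final target, as a percentage of the substrate charged, in north-east

**How far had oak got at its last reading?**
At 8.00 min target reads 27% and substrate 79%. Each reading is a measure of conversion, so I take their mean, 24.0%.

**What does that say about north-west?**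
It has oak's temperature. Its enzyme times time is 10.0 times oak's, and I guess that this product sets the progress.

**So a straight line?**
That is my first answer, and it gives 240% of the charge. This is impossible, since it is more than was charged. The rate must fall as substrate falls.

**Put that back in. How does it fall?**
If the rate follows substrate to the first power, the fraction left is multiplied by the same factor in each oak-sized interval. North-west then ends at 93.6% target.

**Why the first power?**
I have no proof of it. Oak reads just 24.0% conversion, and with a scatter of 2 percentage points I do not separate the orders over so short a stretch.

**Then go round once more.**
Suppose the rate follows the square of substrate, a pseudo-second-order law at constant enzyme. Then substrate used over substrate left, which I call the clock, grows in proportion to enzyme times time. Oak's clock stands at 0.316. North-west's clock becomes 3.16, which leaves 24.1% substrate and gives 75.9% target.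

**Which do you commit to?**
I commit to the clock, with the first-power figure as the upper end. That is a choice. The readings do not make it for me. Temperature stays a guess.

The forecast is different. It names north-east and gives north-west 94%, south 88%, east 25% and north-east 97%. Its north-west stands above my 75.9%. In its own words: “North-east is my best guess for highest, though the temperature effects are guesses.”

The flasks gave north-west 78.1%, south 50.3%, east 62.8% and north-east 84.5%, so north-east stood highest.

    substrate + free enzyme → target + free enzyme, rate k1*[substrate]^2*[free enzyme]/(1 + ([substrate]/Kh1)^2) (0.111 M, k = 18600 M⁻² s⁻¹, Ea = 15.0 kJ mol⁻¹)
    free enzyme → unfolded enzyme (k = 8.05 × 10⁻⁵ s⁻¹, Ea = 254 kJ mol⁻¹)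
    target ⇌ isomer of the product (K = 1.52, k = 4.24 × 10⁻⁴ s⁻¹, Ea = 101 kJ mol⁻¹, ΔH = −21.0 kJ mol⁻¹)
    (constants at 40 °C)

In north-east at 40.0 min, target was being made 3.98 times faster than it was used up, each step taken net. The passing of target into isomer of the product had there, by its forward rate alone, a half-life of 13 h, long against the 40 min of the run. North-west left 22% substrate, a clock of 3.55 against the 3.16 reckoned from oak. North-east, with 13% left, had a clock 2.09 times the one reckoned for north-west. Carried to a neighbour flask, which is north-east with 1.20 µM free enzyme, the clock leaves 38.7% substrate, and that flask held 40%.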